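The earlier runs and the new flask are calculated for an exercise, and the scatter is random.

| flask | E | Z | remark | time |
|---|---|---|---|---|
| Wednesday's | 0.25 M | 200 mM (held) | run made earlier |  |
| Monday's | 1 M | 200 mM (held) | run made earlier |  |
| flask | 0.50 M | 200 mM (held) |  | 8.0 d |

| run | time / d | ED / % |
|---|---|---|
| Wednesday's | 0.833 | 59.4 |
| Wednesday's | 1.25 | 78.5 |
| Wednesday's | 2.00 | 90.3 |
| Wednesday's | 4.00 | 72.7 |
| Wednesday's | 6.00 | 57.4 |
| Wednesday's | 10.0 | 32.9 |
| Monday's | 0.833 | 23.5 |
| Monday's | 1.25 | 35.1 |
| Monday's | 2.00 | 56.9 |
| Monday's | 4.00 | 87.9 |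
| Monday's | 6.00 | 81.5 |
| Monday's | 10.0 | 52.8 |

(standard deviation of a reading: 1 percentage point)

- at the start none of D is dissolved
- steps thought possible: E + D -> ED; D + ED -> DED; Z <-> D

- ochre: doubling the transfer coefficient of Z, all else as stated
- green: doubling the saturation concentration of Z, all else as stated

- how much ED there is at 8.0 d, in percent of the E charged
- the change that raises the amount of ED at 8.0 d, in percent of the E charged most ("none" if none brings more than 2 percentage points) (ochre / green / none)
- amount of ED at 8.0 d, in percent of the E charged, after ochre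

1. An easy step first: Monday's ED climbs steadily from 0.833 d to 2.00 d, at 0.286 M d⁻¹. This reading, N, is taken as the ceiling of gas uptake, the rate-limiting step of that stretch.

2. The charge of E divided by N gives 1.75 d for this flask: the fill time t_F, the time the gas needs at the ceiling to convert the E charged.

3. Monday's highest reading stands at 4.00 d, later than its t_F of 3.49 d. Wednesday's stands at 2.00 d, later than its t_F of 0.874 d. So in these two runs the highest reading stands at 1.14 and 2.29 times t_F.

4. Turned round: this reckoning takes it that ochre or green can raise ED at 8.0 d if ED is still growing then, which asks for E to be left at that time. In this flask 8.0 d is 4.57 times t_F, further out than the highest reading of either run. Without E the listed steps make no ED, so more D feeds D + ED → DED. This reckoning gives a sign and no amount.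

5. The forecast gives 50% (45% to 55%), and 40% (33% to 47%) after ochre: “Both lower ED, so the answer is none”.

6. The flask gives 50.8%, and 42.6% after ochre; the choice is none.

    E + D → ED (k = 2.78 × 10⁻⁴ M⁻¹ s⁻¹)
    D + ED → DED (k = 7.81 × 10⁻⁶ M⁻¹ s⁻¹)
    Z ⇌ D, rate k3*(csat - [D]) (kL = 1.93 × 10⁻⁵ s⁻¹)

7. Ochre moves ED by −8.2 percentage points and green by −31 points. Against this flask's t_F of 1.75 d, E stands at 0.0247% at 4.00 d, with ED at 81.4% and DED at 18.5%. A neighbour charged with 1.2 M of E has a t_F of 4.19 d, still before 8.0 d, and at that time it holds E at 0%, DED at 30.2% and ED at 69.8%.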